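- Slowness is the first thing you see: in the noon run and the dawn run, left-handed product rises more and more slowly with left-handed substrate still unreacted.

common to all: left-handed substrate 0.020 M; right-handed substrate 0.020 M; free catalyst 5 mol%
- noon: partner 2 equiv (fed, over 4.0 min); protic impurity 2 mM; the very flask that is asked about, followed so far
- dawn: partner 1 equiv (fed, over 4.0 min); protic impurity 2 mM; run made earlier
- flask: partner 2.00 equiv (fed, over 4.0 min); protic impurity 2.00 mM; time 4.0 h

noon run (percent of the left-handed substrate and right-handed substrate together charged)

| time / min | left-handed product / % | right-handed substrate / % |
|---|---|---|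
| 4.00 | 7.7 | 50.0 |
| 12.0 | 22.2 | 49.9 |
| 20.0 | 28.5 | 47.9 |
| 30.0 | 35.4 | 49.1 |
| 50.0 | 37.9 | 48.5 |

dawn run (percent of the left-handed substrate and right-handed substrate together charged)

| time / h | left-handed product / % | right-handed substrate / % |
|---|---|---|
| 0.333 | 17.4 | 49.1 |
| 0.667 | 27.6 | 48.7 |
| 1.00 | 31.6 | 49.4 |
| 2.00 | 33.4 | 49.0 |
| 4.00 | 36.5 | 49.2 |

(readings scatter by 1 percentage point)

- free catalyst is single-handed; left-handed substrate and right-handed substrate are mirror images of each other, charged as a racemate, each of them at the stated concentration
- the numbers in the tables scatter with a standard deviation of 1 percentage point
- on the list of suspects stand: partner + catalyst intermediate B -> free catalyst + right-handed product; free catalyst + right-handed substrate <-> catalyst intermediate B; free catalyst -> spent catalyst; partner + protic impurity -> quenched reagent; free catalyst + left-handed substrate <-> catalyst intermediate A; partner + catalyst intermediate A -> free catalyst + left-handed product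

1. amount of left-handed product at 4.0 h, in percent of the left-handed substrate and right-handed substrate together charged
2. amount of right-handed substrate at 4.0 h, in percent of the left-handed substrate and right-handed substrate together charged
3. amount of right-handed product at 4.0 h, in percent of the left-handed substrate and right-handed substrate together charged

- The last two dawn readings differ by 3.1 percentage points, and each reading scatters by 1 point, so dawn may still be creeping and these two readings do not tell what slows it. I assume that free catalyst is being lost, one of the suspects, and reckon on that assumption.
- A bench rule suits this. Treat left-handed substrate as pseudo-first-order, with a rate constant proportional to partner and to live catalyst. Then the natural log of charged over unreacted left-handed substrate adds up over the catalyst's life.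
- To find the order in partner, compare that log at the same time in both runs. At 20.0 min, noon stands at 1.97 times dawn, and noon has twice the partner, so the order reads close to one, as far as two scattered readings can show.
- Dawn ends with a log of 1.31. I therefore carry 2.58 as the flask's lifetime log-conversion, the natural log of charged over unreacted left-handed substrate once catalyst activity has ended. That gives 46.2 % left-handed product.
- The rule's border is partner falling well below its charge. If protic impurity reacts whole, product and impurity leave dawn 17.0 % of its partner, so dawn's end lies past that border and my figure is rough.
- Right-handed substrate stays flat within the scatter, so I take noon's last 48.5 %, which leaves 1.5 points for right-handed product.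
- The forecast, lower than my figure for left-handed product, gives 40 %, 49 % and 1 % for left-handed product, right-handed substrate and right-handed product, holding that “The plateaus show the catalyst dying”.
- The flask gives 45.3 %, 47.2 % and 2.82 %, in that order.

    partner + catalyst intermediate B → free catalyst + right-handed product (k = 0.0662 M⁻¹ s⁻¹)
    free catalyst + right-handed substrate ⇌ catalyst intermediate B (K = 32.4 M⁻¹, k = 37.3 M⁻¹ s⁻¹)
    free catalyst → spent catalyst (k = 8.91 × 10⁻⁴ s⁻¹)
    partner + protic impurity → quenched reagent (k = 0.0219 M⁻¹ s⁻¹)
    free catalyst + left-handed substrate ⇌ catalyst intermediate A (K = 131 M⁻¹, k = 4.82 M⁻¹ s⁻¹)
    partner + catalyst intermediate A → free catalyst + left-handed product (k = 1.21 M⁻¹ s⁻¹)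

- The flask keeps 9.5 % of its left-handed substrate unreacted, a log-conversion of 2.35, below the carried 2.58. At 4.00 h, the forward binding of left-handed substrate alone has a half-life of 71 h, far longer than the run of 4.0 h, and spent catalyst stands at 99.9 % of the catalyst charged. Scaled to a neighbouring flask, the same flask with 1.2 mol% of free catalyst, 2.58 becomes 0.620, which leaves 53.8 % of left-handed substrate unreacted; that neighbouring flask keeps 52 %.

The data are calculated with constants of no real substance, noise included.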